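**Retrosynthetic overview**

1. Numbering: C1 (quaternary, geranyl), C2H2, C3H=C4(CH3), C5H, C6H2, C7H, C8(CH3)2, O9, C10=C11(prenyl), C12=O, C13, C14; ring A = C1-C2-C3-C4-C5-C14, ring B = C5-C6-C7-C13-C14, ring C = C7-C8-O9-C10-C13, ring D = C1-C12-C11-C10-C13-C14.
2. Feature: C13 is the gamma-carbon of the C10=C11-C12=O vinylogous ester and lies four atoms from C7 of a C7-C8 oxirane whose oxygen stays on C8, within reach of C10. Rings B and C are therefore cut together (C7-C13, then O9-C10) back to the bicyclic epoxy vinylogous methyl ester 17; the C13 hydroxyl is added last.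
3. 17 comes from a ring A/D ketol: the C3=C4 methyl alkene from the C4 ketone (enol triflate, methyl coupling), the vinylogous ester from a ring-D 1,3-dione (C11 prenylation, O-methylation), and that dione from a C10 carbinol.
4. The ketol is cut at C5-C14 (D-proline desymmetrising aldol, sets C1, C5, C14) to a triketone made by Michael addition of 2-geranyl-5-hydroxycyclohexane-1,3-dione (from phloroglucinol) to an (S)-epoxy vinyl ketone (Shi epoxidation sets C7).
5. Ring order: D (phloroglucinol core), A (aldol), then B and C in one operation. The oxirane is made on the side-chain fragment before any geranyl or prenyl group is present, so no late choice between trisubstituted alkenes arises.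

Key step: step 13

Remark: a 2-geranylphloroglucinol would take a Michael acceptor at its free ring carbons, so the non-aromatic 5-hydroxy-1,3-dione 7 is used and the C10 ketone is restored in step 8.
Remark: 9, 10 and 11 carry the C10 carbinol as both epimers (9 is drawn as its enol, 7 as the diketone); this centre is removed in step 8.
Remark: from 11 on, the tertiary C14 hydroxyl lies 1,4 to the oxirane, so acids are excluded (buffered work-ups, Et3N-deactivated silica; the acidic 1,3-diones 12 and 14 are used at once).
Assumption: the D-fructose-derived Shi ketone gives the (R)-oxirane from 2-methylalk-2-enes, so its enantiomer is specified for the (S)-oxirane.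

**Route**

Step 1
Reactants: 1 5-methylhex-4-enoic acid
Product: 3 N-methoxy-N,5-dimethylhex-4-enamide, via acyl imidazolide 2 (not isolated)
Conditions: 1,1'-carbonyldiimidazole, CH2Cl2, rt; then MeNH(OMe)·HCl, rt
Reagents that add atoms: N,O-dimethylhydroxylamine hydrochloride, CNOC.Cl
Why: Amide coupling through the acyl imidazolide (carbonyldiimidazole activation), which acylates the amine freed from its hydrochloride by imidazole; no stereocentre is formed.

Step 2
Reactants: 3 N-methoxy-N,5-dimethylhex-4-enamide
Product: 4 (S)-3-(3,3-dimethyloxiran-2-yl)-N-methoxy-N-methylpropanamide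
Conditions: L-fructose-derived Shi ketone (0.3 equiv), Oxone (2KHSO5·KHSO4·K2SO4), K2CO3, Bu4NHSO4, MeCN–CH2(OMe)2–aq. Na2B4O7 buffer (pH 10.5), 0 °C
Reagents that add atoms: potassium peroxymonosulfate (active part of Oxone), [K+].[O-]S(=O)(=O)OO
Why: Shi asymmetric epoxidation: the chiral dioxirane formed in situ attacks the only alkene, an electron-rich trisubstituted one, through the spiro transition state, and this enantiomer of the ketone should set C7 as (S); the Weinreb amide is inert.

Step 3
Reactants: 4 (S)-3-(3,3-dimethyloxiran-2-yl)-N-methoxy-N-methylpropanamide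
Product: 5 (S)-1-(3,3-dimethyloxiran-2-yl)pent-4-en-3-one
Conditions: CH2=CHMgBr, THF, −78 to −20 °C; inverse quench into cold aq. NH4Cl; used without storage
Reagents that add atoms: vinylmagnesium bromide, C=C[Mg]Br
Why: Weinreb ketone synthesis: the magnesium chelate of the tetrahedral adduct survives until work-up, so the vinyl ketone is not attacked again, and the trisubstituted oxirane does not react with the Grignard reagent at this temperature; C7 is untouched.

Step 4
Reactants: 6 phloroglucinol
Product: 7 5-hydroxycyclohexane-1,3-dione (dihydrophloroglucinol)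
Conditions: NaBH4, H2O, 0 °C to rt; then cold dil. HCl to pH 5
Reagents that add atoms: none
Why: Known partial reduction of phloroglucinol: hydride adds to one carbonyl of the triketo tautomer in water and the 1,3-dione enolate that results resists further reduction, giving a non-aromatic, achiral 5-hydroxy-1,3-dione.

Step 5
Reactants: 7 5-hydroxycyclohexane-1,3-dione; 8 geranyl bromide
Product: 9 2-geranyl-5-hydroxycyclohexane-1,3-dione (enol form, racemic at the carbinol carbon)
Conditions: aq. KOH (1 equiv), rt; then pH 5 at 0 °C
Reagents that add atoms: none
Why: C-alkylation of a cyclic 1,3-dione enolate with an allylic bromide in water, where hydrogen bonding to the enolate oxygens favours reaction at C2 (the future C1), the only nucleophilic carbon of 7.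

Step 6
Reactants: 9 2-geranyl-5-hydroxycyclohexane-1,3-dione; 5 (S)-1-(3,3-dimethyloxiran-2-yl)pent-4-en-3-one
Product: 10 2-geranyl-5-hydroxy-2-[5-((S)-3,3-dimethyloxiran-2-yl)-3-oxopentyl]cyclohexane-1,3-dione (both ring isomers)
Conditions: Et3N (cat.), CH2Cl2, rt
Reagents that add atoms: none
Why: Amine-catalysed Michael addition of a 2-substituted cyclohexane-1,3-dione to a vinyl ketone, the standard entry to Hajos–Parrish-type triketones; it makes C1 quaternary while the two ring carbonyls stay equivalent apart from the remote C7.

Step 7
Reactants: 10 the triketone from step 6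
Product: 11 cis-fused ring A/D ketol: C1 geranyl, C4 ketone, C5 (3,3-dimethyloxiran-2-yl)methyl, C10 carbinol (both epimers), C12 ketone, C14 tertiary hydroxyl cis to geranyl and cis to C5–H
Conditions: D-proline (30 mol %), DMF, rt
Reagents that add atoms: none
Why: Hajos–Parrish–Eder–Sauer–Wiechert aldol: the (E)-enamine of the side-chain ketone with D-proline adds through C5 to one of the two enantiotopic ring carbonyls in the carboxylic-acid-bridged chair transition state, which should set C1 and C14 (cis-fused ketol, hydroxyl cis to geranyl, the sense opposite to the L-proline Wieland–Miescher series) and C5 (anti aldol, C5–H cis to the C14 hydroxyl); without acid co-catalyst or heat the ketol should not lose water.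

Step 8
Reactants: 11 the ketol from step 7
Product: 12 ring A/D ketol with the ring-D 1,3-dione (C10/C12, drawn as the C10 enol), C4 ketone and C14 hydroxyl unchanged
Conditions: Dess–Martin periodinane, pyridine, CH2Cl2, 0 °C; aq. Na2S2O3 then pH 6 buffer; used at once
Reagents that add atoms: none
Why: Dess–Martin oxidation of the secondary C10 carbinol to the ketone, which enolises to the 1,3-dione; the tertiary C14 alcohol cannot be oxidised, oxirane and alkenes are inert, and both C10 epimers give the same product.

Step 9
Reactants: 12 the 1,3-dione from step 8; 13 prenyl bromide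
Product: 14 the C11-prenylated 1,3-dione (C10 enol form)
Conditions: iPr2NEt, Pd(PPh3)4 (5 mol %), THF, 0 °C to rt
Reagents that add atoms: none
Why: Tsuji–Trost-type C-allylation: the 1,3-dione enolate attacks the unsubstituted terminus of the (1,1-dimethylallyl)palladium complex formed from prenyl bromide and zerovalent palladium, and any O-prenyl enol ether re-ionises under the catalyst, so prenyl ends on C11, the only carbon between the two carbonyls.

Step 10
Reactants: 14 the C11-prenylated 1,3-dione
Product: 15 vinylogous methyl ester (C10 OMe, C11 prenyl, C12 ketone) with C4 ketone and free C14 hydroxyl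
Conditions: Me2SO4, K2CO3, acetone, 0 °C to rt
Reagents that add atoms: dimethyl sulfate, COS(=O)(=O)OC
Why: O-alkylation of the potassium enolate of a 2-substituted 1,3-dione with a hard electrophile (classical vinylogous ester formation), expected mainly at O10 because O12 is shielded by the quaternary C1; the minor O12-methyl isomer is removed by chromatography, and the weak base should leave C5 alone.

Step 11
Reactants: 15 the vinylogous methyl ester ketone
Product: 16 C3=C4 enol triflate (triflate on C4)
Conditions: LiN(iPr)2 (2.2 equiv), THF, −78 °C; Comins' reagent, −78 to −40 °C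
Reagents that add atoms: N-(5-chloropyridin-2-yl)-1,1,1-trifluoro-N-(trifluoromethylsulfonyl)methanesulfonamide (Comins' reagent), FC(F)(F)S(=O)(=O)N(c1ccc(Cl)cn1)S(=O)(=O)C(F)(F)F
Why: Kinetic enolisation and O-triflation: after lithiation of the C14 hydroxyl, the amide base removes a proton from the unhindered C3 methylene of the C4 ketone (C5 is tertiary and next to the alkoxide, and the gamma-protons at C13 react more slowly at −78 °C), and the cold temperature keeps the lithium aldolate from retro-aldol cleavage.

Step 12
Reactants: 16 the enol triflate
Product: 17 ring A/D vinylogous methyl ester with C3=C4 methyl alkene, free C14 hydroxyl and the (S)-(3,3-dimethyloxiran-2-yl)methyl group on C5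
Conditions: Me2Zn, Pd(PPh3)4 (5 mol %), THF, 0 °C to rt
Reagents that add atoms: dimethylzinc, C[Zn]C
Why: Negishi coupling of an alkenyl triflate with Me2Zn under zerovalent palladium catalysis puts the methyl group on C4 and keeps the double bond at C3=C4; ketone, oxirane and tertiary alcohol are tolerated at this temperature.

Step 13
Reactants: 17 the epoxy vinylogous methyl ester
Product: 19 13-deoxy tetracycle (rings A, B, C and D; C13–H in place of the C13 hydroxyl), via ring-B-closed tertiary alcohol 18 (not isolated)
Conditions: LiN(iPr)2 (2.3 equiv), THF, −78 °C to rt; aq. NH4Cl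
Reagents that add atoms: none
Why: Proposed new method: after the C14 hydroxyl is lithiated, LiN(iPr)2 removes a C13 proton (C1 is quaternary and C11 fully substituted, so C13 is the only carbon acid) to give the gamma-dienolate of the vinylogous ester, whose C13 terminus opens the oxirane at the nearer, secondary carbon C7 with inversion (C7-C13), and the C8 alkoxide set free adds to the beta-carbon C10 and expels methoxide (O9-C10). The closest known reactions are the intramolecular opening of epoxides by ketone and nitrile anions, gamma-alkylation of dienolates of alpha'-blocked 3-alkoxyenones, and alkoxide exchange at the beta-carbon of vinylogous esters. Ring B closes 5-exo-tet with the dienolate double bond outside the new ring, and ring C closes 5-exo-trig by addition and then elimination. C7 is set by the (S)-oxirane through inversion, which also puts C8 on the face of ring B that carries C10, and C13 is set by the short tether from C14 through C5 and C6, which reaches only the dienolate face syn to C5 (cis B/D fusion, C13–H on the side of the C14 oxygen). The step needs carbon C13 and not the C14 alkoxide to attack the oxirane, gamma- and not alpha-attack, and C7 and not C8 as the site: the hindered lithium tertiary alkoxide is a poor nucleophile (as in alkylations of beta-hydroxy carbonyl dianions, which occur at carbon) and would have to form a trans-fused oxolane, attack through C11 would need a bridged seven-membered ring, and C8 is tertiary and 6-endo. The C14 oxygen, present as an oxide, cannot leave by beta-elimination from the dienolate.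

Step 14
Reactants: 19 the 13-deoxy tetracycle
Product: 20 CNP0323114.1 (target)
Conditions: KN(SiMe3)2 (2.3 equiv), THF, −78 °C; 3-phenyl-2-(phenylsulfonyl)oxaziridine, −78 to −40 °C; aq. NH4Cl
Reagents that add atoms: 3-phenyl-2-(phenylsulfonyl)oxaziridine, O=S(=O)(N1OC1c1ccccc1)c1ccccc1
Why: Davis oxidation of a potassium dienolate: after the C14 hydroxyl, the only acidic C–H is C13–H, which stands nearly perpendicular to the enone plane, and the oxaziridine transfers oxygen to the gamma-terminus C13 (C11 is fully substituted and attack there would break the vinylogous ester conjugation) on its only open face, that of the departing hydrogen, since the other three positions are ring bonds; this gives the C13 hydroxyl cis to the C14 hydroxyl.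

**Compound list**

1 | 5-methylhex-4-enoic acid | CC(C)=CCCC(=O)O | starting material
2 | 1-(5-methylhex-4-enoyl)imidazole (not isolated) | CC(C)=CCCC(=O)n1ccnc1 | intermediate
3 | N-methoxy-N,5-dimethylhex-4-enamide | CC(C)=CCCC(=O)N(C)OC | intermediate
4 | (S)-3-(3,3-dimethyloxiran-2-yl)-N-methoxy-N-methylpropanamide | CON(C)C(=O)CC[C@@H]1OC1(C)C | intermediate
5 | (S)-1-(3,3-dimethyloxiran-2-yl)pent-4-en-3-one | C=CC(=O)CC[C@@H]1OC1(C)C | intermediate
6 | phloroglucinol | Oc1cc(O)cc(O)c1 | starting material
7 | 5-hydroxycyclohexane-1,3-dione | O=C1CC(O)CC(=O)C1 | intermediate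
8 | geranyl bromide | CC(C)=CCC/C(C)=C/CBr | starting material
9 | 2-geranyl-5-hydroxycyclohexane-1,3-dione, enol form, racemic carbinol | CC(C)=CCC/C(C)=C/CC1=C(O)CC(O)CC1=O | intermediate
10 | 2-geranyl-5-hydroxy-2-[5-((S)-3,3-dimethyloxiran-2-yl)-3-oxopentyl]cyclohexane-1,3-dione, both ring isomers | CC(C)=CCC/C(C)=C/CC1(CCC(=O)CC[C@@H]2OC2(C)C)C(=O)CC(O)CC1=O | intermediate
11 | ring A/D ketol, C10 carbinol (both epimers), C4 and C12 ketones, C14 hydroxyl | CC(C)=CCC/C(C)=C/C[C@]12CCC(=O)[C@H](C[C@@H]3OC3(C)C)[C@]2(O)CC(O)CC1=O | intermediate
12 | ring A/D ketol with ring-D 1,3-dione (C10 enol) | CC(C)=CCC/C(C)=C/C[C@]12CCC(=O)[C@H](C[C@@H]3OC3(C)C)[C@]2(O)CC(O)=CC1=O | intermediate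
13 | prenyl bromide | CC(C)=CCBr | starting material
14 | C11-prenylated ring-D 1,3-dione (C10 enol) | CC(C)=CCC/C(C)=C/C[C@]12CCC(=O)[C@H](C[C@@H]3OC3(C)C)[C@]2(O)CC(O)=C(CC=C(C)C)C1=O | intermediate
15 | vinylogous methyl ester with C4 ketone | CC(C)=CCC/C(C)=C/C[C@]12CCC(=O)[C@H](C[C@@H]3OC3(C)C)[C@]2(O)CC(OC)=C(CC=C(C)C)C1=O | intermediate
16 | C3=C4 enol triflate | CC(C)=CCC/C(C)=C/C[C@]12CC=C(OS(=O)(=O)C(F)(F)F)[C@H](C[C@@H]3OC3(C)C)[C@]2(O)CC(OC)=C(CC=C(C)C)C1=O | intermediate
17 | epoxy vinylogous methyl ester (key-step precursor) | CC(C)=CCC/C(C)=C/C[C@]12CC=C(C)[C@H](C[C@@H]3OC3(C)C)[C@]2(O)CC(OC)=C(CC=C(C)C)C1=O | intermediate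
18 | ring-B-closed vinylogous methyl ester with C8 tertiary alcohol (not isolated) | CC(C)=CCC/C(C)=C/C[C@]12CC=C(C)[C@@H]3C[C@H](C(C)(C)O)[C@H](C(OC)=C(CC=C(C)C)C1=O)[C@@]32O | intermediate
19 | 13-deoxy tetracycle | CC(C)=CCC/C(C)=C/C[C@]12CC=C(C)[C@@H]3C[C@@H]4C(C)(C)OC(=C(CC=C(C)C)C1=O)[C@@H]4[C@@]32O | intermediate
20 | CNP0323114.1 | CC(C)=CCC/C(C)=C/C[C@]12CC=C(C)[C@@H]3C[C@@H]4C(C)(C)OC(=C(CC=C(C)C)C1=O)[C@]4(O)[C@@]32O | target

**Step count**

Total: 14 steps. Longest linear sequence: 12 steps (1 to 20 through steps 1–3 and 6–14).

**Steps most likely to fail**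

Step 13 (key step). The lithium C14 alkoxide may open the oxirane itself to give an oxolane, gamma-deprotonation may be incomplete, or the dienolate may react too slowly so that base-induced isomerisation of the oxirane takes over. The fallback uses known 1,3-dicarbonyl dianion chemistry; it sets out from 17 and returns at 19. Aqueous LiOH in THF hydrolyses the methyl enol ether to the free ring-D 1,3-dione F1. LiN(iPr)2 (3.3 equiv, THF, −78 to 0 °C) then forms the alkoxide and the dione dianion, whose terminal carbon C13 is far more nucleophilic than the alkoxide and opens the oxirane at C7 to give the ring-B-closed dione diol F2. Pyridinium p-toluenesulfonate in benzene cyclodehydrates F2 between the C8 hydroxyl and C10 to the enol ether 19.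

Step 7. The ketol may lose water across C5–C14 to the Wieland–Miescher-type enone, and discrimination between the two ring carbonyls may be incomplete. The fallback replaces catalyst control by resolution through the existing (S)-oxirane; it sets out from 10 and returns at 11. Pyrrolidine (cat., Et2O, 0 °C, short reaction time) closes ring A without facial control but with the same cis-ketol, anti-C5 relative configuration. The two ring-enantiomeric ketols are then diastereomers, 11 and the 1,5,14-epimeric ketol F3, and are separated on Et3N-deactivated silica; F3 can be returned to 10 by amine-catalysed retro-aldol and recycled.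

Step 14. Deprotonation at C13 may be incomplete because this carbon must flatten at the junction of rings B, C and D, and oxygen may be transferred to C11 instead. The fallback hydroxylates before ring C exists; it sets out from 17 and returns at 20. The cascade is run with LiN(iPr)2 (3.3 equiv) at −40 °C so that the ring-B-closed intermediate is deprotonated again at C13, where the dienolate is part of an unstrained cis-fused bicycle. Quenching with the sulfonyloxaziridine gives the 13-hydroxy ring-C-open vinylogous methyl ester F4, and NaH in THF at 0 °C then closes ring C by alkoxide addition and loss of methoxide to give 20.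

Further compounds
F1 | step 13 | ring A/D epoxy 1,3-dione (C10 hydroxyl in place of the methoxy group of 17) | CC(C)=CCC/C(C)=C/C[C@]12CC=C(C)[C@H](C[C@@H]3OC3(C)C)[C@]2(O)CC(O)=C(CC=C(C)C)C1=O
F2 | step 13 | ring-B-closed 1,3-dione with C8 and C14 tertiary alcohols | CC(C)=CCC/C(C)=C/C[C@]12CC=C(C)[C@@H]3C[C@H](C(C)(C)O)[C@H](C(O)=C(CC=C(C)C)C1=O)[C@@]32O
F3 | step 7 | 1,5,14-epimeric ketol (ring stereocentres inverted, (S)-oxirane kept, both C10 epimers) | CC(C)=CCC/C(C)=C/C[C@@]12CCC(=O)[C@@H](C[C@@H]3OC3(C)C)[C@@]2(O)CC(O)CC1=O
F4 | step 14 | 13-hydroxy ring-B-closed vinylogous methyl ester with C8 tertiary alcohol | CC(C)=CCC/C(C)=C/C[C@]12CC=C(C)[C@@H]3C[C@H](C(C)(C)O)[C@](O)(C(OC)=C(CC=C(C)C)C1=O)[C@@]32O
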